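## The problem

Niruriflavone (21) is a flavone: benzene ring A is fused through C4a–C8a to 4-pyranone ring C, which carries the 4-methoxyphenyl ring B at C2. It has no stereocentre, so the whole difficulty is positional. Ring A is pentasubstituted in a fixed order: OH at C5, SO3H at C6, OH at C7, H at C8. C6 and C8 each lie between two oxygen donors and respond to electrophiles in much the same way, so sulfonation of the parent 5,7-dihydroxyflavone cannot be trusted to choose C6. The sulfonic acid is a strong, water-soluble acid that is awkward to carry and purify, and on so electron-rich a ring it can be lost again by ipso protonation in hot acid; it should therefore arrive last and under mild conditions. The 4'-methyl ether must stay while O7 is set free, so O7 needs a group that leaves under conditions harmless to an anisole, and the 4-pyranone ring, once made, is opened by hydroxide or alkoxide. The feature that offers a way in is the sequence C5(OH)–C6(X)–C7(O)–C8(H) attached to the C4a=C8a bond of ring C. A resorcinol with a substituent between its two oxygens, fused to an enone double bond, is what a vinylketene (C5, C8 and the C8a=C4a bond) and an ynol ether (C6, C7) give on benzannulation; if X is silicon, C6 is marked for ipso exchange to sulfur.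

## Retrosynthesis

**21 to 18.** The C6–S bond is cut and replaced by a C6–SiMe3 bond, and O7–H is replaced by O7–Si(i-Pr)3. The neighbouring cut, C6–H sulfonation of the parent flavone, offers no handle to tell C6 from C8. Carrying a protected sulfonate through the synthesis would require a sulfur-bearing alkyne and a harsh final deprotection. Compound 18 is neutral, lipophilic and chromatographable. The forward reaction must put the sulfur electrophile on the silicon-bearing carbon in preference to C8–H, and must then free O7 without touching the 4'-methyl ether; a silyl ether and fluoride meet the second demand.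

**18 to 9 and 14.** Four bonds of ring A are cut: C8–C8a, C4a–C5, C5–C6 and C7–C8. Ring A disappears and two open-chain partners remain: pyranone diazoketone 9, which supplies C5, C8 and the C4a=C8a bond, and siloxyalkyne 14, which supplies C6 and C7. The usual flavone cuts through ring C would leave a pentasubstituted benzene that still has to be differentiated at C6. This cut instead lets the substitution pattern come from the way the two partners join, through ketene 15, cyclobutenone 16 and dienylketene 17. The forward reaction needs one selectivity, the orientation of the ketene–alkyne union, and the polarisation of 14 supplies it.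

**9 to 7.** The bond between the acyl carbon and the diazo carbon is cut. This returns carboxylic acid 7 (through acid chloride 8) and a one-carbon diazoalkane. The alternative, diazo transfer to a methyl ketone, would need an extra carbon–carbon bond formation on the pyranone. The forward step only requires that the acid be activated without disturbing the pyranone carbonyl.

**7 to 5.** The ring C bond O1–C2 of the pyranone is cut (and the ester restored). This opens 7, through ester 6, to the open-chain triketo ester 5, in which all three ring C carbonyls and the carboxyl carbon are already in place. Cyclodehydration of a 1,3,5-tricarbonyl chain under acid is the standard route to 4-pyranones and avoids base after the ring exists.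

**5 to 3 and 4, and 3 to 1 and 2.** The bond between the terminal methyl carbon of diketone 3 and one carbonyl carbon of oxalate 4 is cut, and then the central C–C bond of 3 is cut to give acetophenone 1 and acetate 2. Both are Claisen condensations of commodity esters. The only demand is that acylation of 3 occurs at the methyl terminus, which thermodynamic control ensures.

**14 to 11 and 12, and 11 to 10.** The O–Si bond of 14 is cut to give silyl triflate 12 and ynolate 13, the conjugate base of silylketene 11. Ketene 11 in turn comes from the commercial ethyl ynol ether 10 by loss of ethene. The ethyl ether 10 could itself serve as the alkyne partner, but a 7-ethyl ether cannot be removed in the presence of the 4'-methyl ether. Exchanging ethyl for triisopropylsilyl costs two steps and buys a fluoride-labile O7 group. The forward step must silylate the ambident ynolate at oxygen.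

## Roads not taken

**Alternative 1:** Biomimetic Claisen cyclisation to ring A.
- Cut and key step: ring A is cut at the bond from C4a to its neighbouring oxygen-bearing ring carbon (C5 or C8a, equivalent by symmetry), unravelling it to a polyketide chain. Forward, Mg(OMe)2 in methanol opens pyranone A2 to triketo ester A3; the C6 carbanion of A3 attacks the ester carbon and aromatisation gives chalcone A1. Ring closure and dehydrogenation then lead to the unsulfonated flavone A4.
- Merits: no protecting groups, cheap reagents, and a short path to the carbon skeleton. Magnesium chelation steers the chain towards the Claisen mode of folding.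
- Weak points: the ring it builds is a symmetrical acyl-trihydroxybenzene, which is available far more simply by acylating the commodity triphenol. In A4, C6 and C8 are still equivalent in kind, and the sulfonic acid has to be placed by a late electrophilic substitution with nothing to direct it. A1 also closes spontaneously to the flavanone, so a separate oxidation is needed, and aldol-type folding of A3 competes.
- Comparison: up to A4 this road is shorter and avoids light and diazo compounds, which must be conceded. The chosen plan sets against it that C6 is marked by silicon in the same event that creates ring A.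

**Alternative 2:** Ring C closed at C2=C3 by intramolecular Wittig reaction.
- Cut and key step: the C2=C3 bond is cut. Forward, heating phosphorane A6 lets the ylide carbon (C3) attack the aryl ester carbonyl (C2); loss of the phosphine oxide closes ring C and gives the bis(benzyloxy)flavone A5. Debenzylation gives A4.
- Merits: the closure is neutral, thermal and well behaved, and avoids the strong base of diketone-based flavone syntheses. Every step is better precedented than the key step chosen here, and the sequence is readily scaled.
- Weak points: ring A comes from a phloroglucinol-type ketone and carries hydrogen at C6. Sulfonation of A5 or A4 must again choose between C6 and C8, and in A5 the C6 position lies between two benzyloxy groups and is the more hindered one. Several steps are also spent on selective benzylation, O-aroylation, bromination and ylide formation before the key step.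
- Comparison: in reliability and scalability this road is superior. The chosen plan sets against it regiochemical certainty at C6, which this road could match only by adding a blocking or directing sequence.

**Alternative 3:** Three-component carbonylative annulation.
- Cut and key step: C4a–C4, C4–C3 and O1–C2 are cut, giving iodophenol A8, carbon monoxide as C4 and aryl alkyne A9. Forward, PdCl2(PPh3)2 in Et2NH under CO effects oxidative addition of A8 to zerovalent palladium, CO insertion, coupling with A9 to an ynone, and amine-mediated 6-endo closure to the neopentyl sulfonate A7.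
- Merits: the sulfur sits at C6 before ring C is closed, so on regiochemistry this road equals the chosen plan. It is also more convergent and purely thermal and catalytic.
- Weak points: the positional problem is moved into the synthesis of the pentasubstituted benzene A8. On a sulfonated triphenol the two hydroxyls flanking sulfur must be benzylated while the para hydroxyl stays free, and one iodine must be placed. The iodide of A8 is flanked by OH and benzyloxy, so insertion is slow and direct coupling to a benzofuran or 5-exo closure to an aurone can compete. The end-game needs nucleophilic cleavage of a neopentyl sulfonate at high temperature and a separate debenzylation.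
- Comparison: if A8 were at hand, this road could well be the shorter one. The chosen plan sets against it that the ring A pattern arises from the annulation and not from differentiating three oxygens of a symmetric arene, and that the final deprotection is one mild operation.

Key step: step 7

## Route

Remark on the chemistry: the target is taken as the free sulfonic acid. It has no stereocentre; the single sp3 centre that appears on the way (in 16) is racemic and is erased within the same step.

Step 1
Reactants: 1 4'-methoxyacetophenone; 2 ethyl acetate
Product: 3 1-(4-methoxyphenyl)butane-1,3-dione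
Conditions: NaH (2 equiv), EtOAc (excess), THF, 0 °C to reflux; aq. HCl
Reagents that add atoms: none
Why: Crossed Claisen condensation: the sodium enolate of 1 is acylated by ethyl acetate, and deprotonation of the β-diketone by the second equivalent of NaH pulls the equilibrium to 3; no stereocentre is formed.

Step 2
Reactants: 3 1-(4-methoxyphenyl)butane-1,3-dione; 4 diethyl oxalate
Product: 5 ethyl 6-(4-methoxyphenyl)-2,4,6-trioxohexanoate
Conditions: NaOEt (2.2 equiv), EtOH/Et2O, 0 °C to rt; cold aq. HCl
Reagents that add atoms: none
Why: Claisen condensation with a non-enolisable, highly electrophilic diester; under equilibrating alkoxide conditions acylation at the central carbon reverts, whereas acylation at the terminal methyl is drained off as the chelated bis-enolate of 5, the established outcome for aroylacetones and oxalates.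

Step 3
Reactants: 5 ethyl 6-(4-methoxyphenyl)-2,4,6-trioxohexanoate
Product: 7 6-(4-methoxyphenyl)-4-oxo-4H-pyran-2-carboxylic acid, via pyranone ethyl ester 6 (not isolated)
Conditions: conc. HCl, AcOH, reflux
Reagents that add atoms: water, O
Why: Acid-catalysed cyclodehydration of the 1,3,5-tricarbonyl chain (the enol oxygen at C6 adds to the C2 ketone, then water is lost) gives the 4-pyranone ester 6, and the same hot aqueous acid hydrolyses the ester. Acid is used because hydroxide would open the pyranone ring, and the anisole ether is not cleaved by HCl.

Step 4
Reactants: 7 6-(4-methoxyphenyl)-4-oxo-4H-pyran-2-carboxylic acid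
Product: 9 2-(2-diazoacetyl)-6-(4-methoxyphenyl)-4H-pyran-4-one, via acid chloride 8 (not isolated)
Conditions: (COCl)2, cat. DMF, CH2Cl2, 0 °C to rt, evaporate; CH2N2 (3 equiv), Et2O/THF, 0 °C
Reagents that add atoms: diazomethane, C=[N+]=[N-]
Why: Acid chloride formation through the chloroiminium species from (COCl)2 and DMF, then C-acylation of diazomethane (the first stage of an Arndt–Eistert sequence). Excess diazomethane removes HCl as chloromethane, so the diazoketone is not converted to the chloromethyl ketone.

Step 5
Reactants: 10 ethoxy(trimethylsilyl)acetylene
Product: 11 trimethylsilylketene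
Conditions: neat, 120 °C, N2; distil
Reagents that add atoms: none
Why: Thermal retro-ene reaction of an ethyl ynol ether (1,5-hydrogen shift with loss of ethene) gives the ketene; the Me3Si group suppresses dimerisation, so 11 can be distilled and kept cold.

Step 6
Reactants: 11 trimethylsilylketene; 12 triisopropylsilyl trifluoromethanesulfonate
Product: 14 trimethyl{[tri(propan-2-yl)silyl]oxyethynyl}silane, via lithium ynolate 13 (not isolated)
Conditions: n-BuLi, THF, −100 °C; then 12, −100 to 0 °C
Reagents that add atoms: none
Why: Deprotonation of the silylketene at very low temperature gives ynolate 13. The bulky, oxygen-philic silyl triflate then attacks the oxygen terminus, as in the O-silylation of ynolates with triisopropylsilyl electrophiles, because the carbon terminus is shielded by Me3Si and would have to carry two large silyl groups.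

Step 7
Reactants: 9 2-(2-diazoacetyl)-6-(4-methoxyphenyl)-4H-pyran-4-one; 14 trimethyl{[tri(propan-2-yl)silyl]oxyethynyl}silane
Product: 18 5-hydroxy-2-(4-methoxyphenyl)-7-{[tri(propan-2-yl)silyl]oxy}-6-(trimethylsilyl)-4H-chromen-4-one, via pyranonylketene 15 (not isolated), via vinylcyclobutenone 16 (not isolated), via dienylketene 17 (not isolated)
Conditions: 14 (1.5 equiv), hν (405–450 nm LEDs), degassed ClCH2CH2Cl, rt; then 80 °C
Reagents that add atoms: none
Why: Danheiser benzannulation in its diazoketone form: light expels N2 from 9 and pyranone C2 migrates to the diazo carbon (photochemical Wolff rearrangement), forming C8–C8a and giving ketene 15, whose vinyl partner is the pyranone C2=C3 bond. The electrophilic ketene carbon bonds to the silyl-bearing carbon of 14 and the ketene α-carbon to the siloxy carbon in a regioselective (2+2) cycloaddition (C5–C6 and C7–C8), giving racemic cyclobutenone 16. Reversible conrotatory 4π opening gives dienylketene 17, and ring A closes by a thermally allowed disrotatory 6π electrocyclisation of the ketene carbon onto pyranone C3 (C4a–C5). Tautomerisation of the resulting cyclohexadienone gives the phenol, so the sp3 centre of 16 is erased and no stereocentre is set. The selectivity needed is the orientation of the (2+2) step: oxygen donation makes the alkyne carbon β to oxygen the nucleophile, and the positive charge building on the siloxy carbon is also β to Me3Si, so both substituents of 14 send silicon to C6. The hydrogen bond from 5-OH to the C4 carbonyl makes the product phenol a poor acyl acceptor for ketene and lets the excited flavone relax by proton transfer, and the long wavelength is chosen to excite the diazo band and not the arylpyranone. The closest known reaction type is the irradiation of aryl and heteroaryl diazomethyl ketones with triisopropylsiloxyalkynes to give resorcinol monosilyl ethers.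

Step 8
Reactants: 18 5-hydroxy-2-(4-methoxyphenyl)-7-{[tri(propan-2-yl)silyl]oxy}-6-(trimethylsilyl)-4H-chromen-4-one
Product: 21 niruriflavone (5,7-dihydroxy-2-(4-methoxyphenyl)-4-oxo-4H-chromene-6-sulfonic acid), via trimethylsilyl sulfonate ester 19 (not isolated), via 7-O-silyl sulfonic acid 20 (not isolated)
Conditions: Me3SiOSO2Cl (1.05 equiv), CH2Cl2, 0 °C to rt; H2O; then aq. HF, MeCN, rt
Reagents that add atoms: trimethylsilyl chlorosulfonate, C[Si](C)(C)OS(=O)(=O)Cl
Why: Electrophilic ipso substitution (sulfodesilylation) of an aryltrimethylsilane: the sulfur electrophile attacks C6 because the arenium ion is stabilised by the β-silicon effect and by both flanking oxygens, and steric compression is relieved as chloride carries Me3Si away. Water cleaves the Si–O–S link of 19 at once, and HF then cleaves the aryl O–Si bond of 20, the ortho sulfonic acid making the phenoxide a good leaving group. No base or Lewis acid is used, so the 4'-methyl ether and ring C are untouched.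

## Compound list

1 | 4'-methoxyacetophenone | COc1ccc(C(C)=O)cc1 | starting material
2 | ethyl acetate | CCOC(C)=O | starting material
3 | 1-(4-methoxyphenyl)butane-1,3-dione | COc1ccc(cc1)C(=O)CC(C)=O | intermediate
4 | diethyl oxalate | CCOC(=O)C(=O)OCC | starting material
5 | ethyl 6-(4-methoxyphenyl)-2,4,6-trioxohexanoate | CCOC(=O)C(=O)CC(=O)CC(=O)c1ccc(OC)cc1 | intermediate
6 | ethyl 6-(4-methoxyphenyl)-4-oxo-4H-pyran-2-carboxylate | CCOC(=O)c1cc(=O)cc(o1)-c1ccc(OC)cc1 | intermediate (not isolated)
7 | 6-(4-methoxyphenyl)-4-oxo-4H-pyran-2-carboxylic acid | COc1ccc(cc1)-c1cc(=O)cc(o1)C(=O)O | intermediate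
8 | 6-(4-methoxyphenyl)-4-oxo-4H-pyran-2-carbonyl chloride | COc1ccc(cc1)-c1cc(=O)cc(o1)C(Cl)=O | intermediate (not isolated)
9 | 2-(2-diazoacetyl)-6-(4-methoxyphenyl)-4H-pyran-4-one | COc1ccc(cc1)-c1cc(=O)cc(o1)C(=O)C=[N+]=[N-] | intermediate
10 | ethoxy(trimethylsilyl)acetylene | CCOC#C[Si](C)(C)C | starting material
11 | trimethylsilylketene | C[Si](C)(C)C=C=O | intermediate
12 | triisopropylsilyl trifluoromethanesulfonate | CC(C)[Si](OS(=O)(=O)C(F)(F)F)(C(C)C)C(C)C | starting material
13 | lithium 2-(trimethylsilyl)ethynolate | C[Si](C)(C)C#C[O-].[Li+] | intermediate (not isolated)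
14 | trimethyl{[tri(propan-2-yl)silyl]oxyethynyl}silane | C[Si](C)(C)C#CO[Si](C(C)C)(C(C)C)C(C)C | intermediate
15 | 6-(4-methoxyphenyl)-2-(2-oxoethenyl)-4H-pyran-4-one (pyranonylketene) | COc1ccc(cc1)-c1cc(=O)cc(o1)C=C=O | intermediate (not isolated)
16 | racemic 4-[6-(4-methoxyphenyl)-4-oxo-4H-pyran-2-yl]-3-{[tri(propan-2-yl)silyl]oxy}-2-(trimethylsilyl)cyclobut-2-en-1-one | COc1ccc(cc1)-c1cc(=O)cc(o1)C1C(=O)C([Si](C)(C)C)=C1O[Si](C(C)C)(C(C)C)C(C)C | intermediate (not isolated)
17 | (3E)-4-[6-(4-methoxyphenyl)-4-oxo-4H-pyran-2-yl]-3-{[tri(propan-2-yl)silyl]oxy}-2-(trimethylsilyl)buta-1,3-dien-1-one | COc1ccc(cc1)-c1cc(=O)cc(o1)/C=C(/O[Si](C(C)C)(C(C)C)C(C)C)C([Si](C)(C)C)=C=O | intermediate (not isolated)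
18 | 5-hydroxy-2-(4-methoxyphenyl)-7-{[tri(propan-2-yl)silyl]oxy}-6-(trimethylsilyl)-4H-chromen-4-one | COc1ccc(-c2cc(=O)c3c(O)c([Si](C)(C)C)c(O[Si](C(C)C)(C(C)C)C(C)C)cc3o2)cc1 | intermediate
19 | trimethylsilyl 5-hydroxy-2-(4-methoxyphenyl)-4-oxo-7-{[tri(propan-2-yl)silyl]oxy}-4H-chromene-6-sulfonate | COc1ccc(-c2cc(=O)c3c(O)c(S(=O)(=O)O[Si](C)(C)C)c(O[Si](C(C)C)(C(C)C)C(C)C)cc3o2)cc1 | intermediate (not isolated)
20 | 5-hydroxy-2-(4-methoxyphenyl)-4-oxo-7-{[tri(propan-2-yl)silyl]oxy}-4H-chromene-6-sulfonic acid | COc1ccc(-c2cc(=O)c3c(O)c(S(=O)(=O)O)c(O[Si](C(C)C)(C(C)C)C(C)C)cc3o2)cc1 | intermediate (not isolated)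
21 | niruriflavone, 5,7-dihydroxy-2-(4-methoxyphenyl)-4-oxo-4H-chromene-6-sulfonic acid | COc1ccc(-c2cc(=O)c3c(O)c(S(=O)(=O)O)c(O)cc3o2)cc1 | target

## Step count and least certain steps

Total steps: 8. Longest linear sequence: 6 steps (steps 1, 2, 3, 4, 7, 8, from 1 to 21); the alkyne branch (steps 5 and 6) joins at step 7.

**Step 7 (key step).** The light may be taken up by the arylpyranone chromophore and, as conversion rises, by the flavone product, so that nitrogen loss stalls or the excited pyranone rearranges or dimerises. The cycloaddition to the doubly silylated, hindered alkyne may also be slow enough for the ketene to dimerise. The fallback generates the same ketene in the dark and sets out from 9. Silver-promoted Wolff rearrangement in water (PhCO2Ag, Et3N, aqueous dioxane; Arndt–Eistert homologation) gives [6-(4-methoxyphenyl)-4-oxo-4H-pyran-2-yl]acetic acid F1. Being a vinylogous β-keto acid, F1 is converted cold and without storage by (COCl)2 into [6-(4-methoxyphenyl)-4-oxo-4H-pyran-2-yl]acetyl chloride F2. Slow addition of Et3N to F2 and 14 in toluene at rt, followed by heating to 80–110 °C, forms ketene 15 by dehydrochlorination; it then passes through 16 and 17 as before. The fallback comes back to the route at 18.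

**Step 8.** Attack of the sulfur electrophile at C8–H (also doubly activated) or at the oxygen of 5-OH may compete with ipso attack, and protons released in the medium may remove silicon before sulfur arrives. The fallback replaces electrophilic sulfonation by halogenation and cross-coupling and sets out from 18. Iododesilylation with ICl (CH2Cl2, −78 °C), which generates no strong acid, gives 5-hydroxy-6-iodo-2-(4-methoxyphenyl)-7-{[tri(propan-2-yl)silyl]oxy}-4H-chromen-4-one F3. Sulfination of the aryl iodide (Pd(OAc)2, PPh3, 1,10-phenanthroline, K2S2O5, HCO2Na, Bu4NBr, DMSO, 70 °C) gives 5-hydroxy-2-(4-methoxyphenyl)-4-oxo-7-{[tri(propan-2-yl)silyl]oxy}-4H-chromene-6-sulfinic acid F4, handled as its salt. Oxidation with aqueous H2O2 and acidification bring the sequence back to the route at 20, which is desilylated as in step 8.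

**Step 6.** Silylation may go to carbon instead of oxygen, since the ynolate is ambident and the bis(silyl)ketene is the more stable isomer, and butyllithium may add to the ketene carbonyl instead of deprotonating it. The fallback avoids the ynolate by making the O–C bond before the triple bond, with isopropyl in place of the O-silyl group; it sets out from 9, whose partner alone is changed. Propan-2-ol, KH and trichloroethylene give (E)-1,2-dichloro-1-(propan-2-yloxy)ethene F5. Treatment of F5 with n-BuLi (2.2 equiv, −78 °C: elimination and chlorine–lithium exchange) and Me3SiCl gives trimethyl[(propan-2-yloxy)ethynyl]silane F6. Benzannulation of 9 with F6 under the conditions of step 7 gives 5-hydroxy-2-(4-methoxyphenyl)-7-(propan-2-yloxy)-6-(trimethylsilyl)-4H-chromen-4-one F7. Sulfodesilylation as in step 8 with aqueous work-up gives 5-hydroxy-2-(4-methoxyphenyl)-4-oxo-7-(propan-2-yloxy)-4H-chromene-6-sulfonic acid F8. BCl3 in CH2Cl2 at 0 °C, which cleaves aryl isopropyl ethers and spares aryl methyl ethers, then brings the sequence back to the route at 21.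

**Step 4.** The chlorinating agent may activate the pyranone carbonyl oxygen (chloropyrylium formation) alongside the carboxyl group, and excess diazomethane may add as a dipole to the acyl-activated C2=C3 bond. The fallback replaces acylation of diazomethane by diazo transfer and sets out from 7. Amide coupling with MeNH(OMe)·HCl (1,1'-carbonyldiimidazole, CH2Cl2) gives the Weinreb amide N-methoxy-6-(4-methoxyphenyl)-N-methyl-4-oxo-4H-pyran-2-carboxamide F9. MeMgBr in THF at −78 °C gives 2-acetyl-6-(4-methoxyphenyl)-4H-pyran-4-one F10. Enolisation with LiN(SiMe3)2 and trifluoroacetylation with CF3CO2CH2CF3 give 4,4,4-trifluoro-1-[6-(4-methoxyphenyl)-4-oxo-4H-pyran-2-yl]butane-1,3-dione F11, which is used crude. Detrifluoroacetylative diazo transfer with MsN3, Et3N and water in MeCN brings the sequence back to the route at 9.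

## Further compounds

F1 | step 7 | [6-(4-methoxyphenyl)-4-oxo-4H-pyran-2-yl]acetic acid | COc1ccc(cc1)-c1cc(=O)cc(o1)CC(=O)O
F2 | step 7 | [6-(4-methoxyphenyl)-4-oxo-4H-pyran-2-yl]acetyl chloride | COc1ccc(cc1)-c1cc(=O)cc(o1)CC(Cl)=O
F3 | step 8 | 5-hydroxy-6-iodo-2-(4-methoxyphenyl)-7-{[tri(propan-2-yl)silyl]oxy}-4H-chromen-4-one | COc1ccc(-c2cc(=O)c3c(O)c(I)c(O[Si](C(C)C)(C(C)C)C(C)C)cc3o2)cc1
F4 | step 8 | 5-hydroxy-2-(4-methoxyphenyl)-4-oxo-7-{[tri(propan-2-yl)silyl]oxy}-4H-chromene-6-sulfinic acid | COc1ccc(-c2cc(=O)c3c(O)c(S(=O)O)c(O[Si](C(C)C)(C(C)C)C(C)C)cc3o2)cc1
F5 | step 6 | (E)-1,2-dichloro-1-(propan-2-yloxy)ethene | CC(C)O/C(Cl)=C\Cl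
F6 | step 6 | trimethyl[(propan-2-yloxy)ethynyl]silane | CC(C)OC#C[Si](C)(C)C
F7 | step 6 | 5-hydroxy-2-(4-methoxyphenyl)-7-(propan-2-yloxy)-6-(trimethylsilyl)-4H-chromen-4-one | COc1ccc(-c2cc(=O)c3c(O)c([Si](C)(C)C)c(OC(C)C)cc3o2)cc1
F8 | step 6 | 5-hydroxy-2-(4-methoxyphenyl)-4-oxo-7-(propan-2-yloxy)-4H-chromene-6-sulfonic acid | COc1ccc(-c2cc(=O)c3c(O)c(S(=O)(=O)O)c(OC(C)C)cc3o2)cc1
F9 | step 4 | N-methoxy-6-(4-methoxyphenyl)-N-methyl-4-oxo-4H-pyran-2-carboxamide | COc1ccc(cc1)-c1cc(=O)cc(o1)C(=O)N(C)OC
F10 | step 4 | 2-acetyl-6-(4-methoxyphenyl)-4H-pyran-4-one | COc1ccc(cc1)-c1cc(=O)cc(o1)C(C)=O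
F11 | step 4 | 4,4,4-trifluoro-1-[6-(4-methoxyphenyl)-4-oxo-4H-pyran-2-yl]butane-1,3-dione | COc1ccc(cc1)-c1cc(=O)cc(o1)C(=O)CC(=O)C(F)(F)F
A1 | alternative 1 | (2E)-3-(4-methoxyphenyl)-1-(2,4,6-trihydroxyphenyl)prop-2-en-1-one | COc1ccc(/C=C/C(=O)c2c(O)cc(O)cc2O)cc1
A2 | alternative 1 | 4-hydroxy-6-[(3E)-4-(4-methoxyphenyl)-2-oxobut-3-en-1-yl]-2H-pyran-2-one | COc1ccc(/C=C/C(=O)Cc2cc(O)cc(=O)o2)cc1
A3 | alternative 1 | methyl (8E)-9-(4-methoxyphenyl)-3,5,7-trioxonon-8-enoate | COC(=O)CC(=O)CC(=O)CC(=O)/C=C/c1ccc(OC)cc1
A4 | alternative 1 | 5,7-dihydroxy-2-(4-methoxyphenyl)-4H-chromen-4-one | COc1ccc(-c2cc(=O)c3c(O)cc(O)cc3o2)cc1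
A5 | alternative 2 | 5,7-bis(benzyloxy)-2-(4-methoxyphenyl)-4H-chromen-4-one | COc1ccc(-c2cc(=O)c3c(OCc4ccccc4)cc(OCc4ccccc4)cc3o2)cc1
A6 | alternative 2 | 3,5-bis(benzyloxy)-2-[(triphenyl-λ5-phosphanylidene)acetyl]phenyl 4-methoxybenzoate | COc1ccc(cc1)C(=O)Oc1cc(OCc2ccccc2)cc(OCc2ccccc2)c1C(=O)C=P(c1ccccc1)(c1ccccc1)c1ccccc1
A7 | alternative 3 | neopentyl 5,7-bis(benzyloxy)-2-(4-methoxyphenyl)-4-oxo-4H-chromene-6-sulfonate | COc1ccc(-c2cc(=O)c3c(OCc4ccccc4)c(S(=O)(=O)OCC(C)(C)C)c(OCc4ccccc4)cc3o2)cc1
A8 | alternative 3 | neopentyl 2,6-bis(benzyloxy)-4-hydroxy-3-iodobenzenesulfonate | CC(C)(C)COS(=O)(=O)c1c(OCc2ccccc2)cc(O)c(I)c1OCc1ccccc1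
A9 | alternative 3 | 1-ethynyl-4-methoxybenzene | COc1ccc(C#C)cc1
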